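Everything rests on treating the eight hydroxyls that flank the ether carbons (C2/C6 of ring A, C3/C5 of rings B, C and D; rings lettered from the 2,4,6-trihydroxyphenoxy end) as acetyl groups. The acetyls first activate a fluorine-bearing carbon between them, so the four diaryl ether bonds are made by iterative fluoride displacement on electron-poor rings. One eightfold Baeyer–Villiger oxidation then converts all eight C-acetyl groups into O-acetyl groups. Its precursor is the octaacetyl pentamer in which the remaining four oxygens (O4 of ring A; O3, O4 and O5 of ring E) are already acetates, so no ring is electron-rich under peracid and the product is the dodecaacetate of the target.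

Key step: step 13

Remark 1: the target has twelve hydroxyls, four diaryl ether bonds and no stereocentre; the lithium adducts 5 to 7 are stereoisomer mixtures that disappear on work-up.
Remark 2: the fluoro diketone is built on a TIPS ether, not a benzyl ether, because s-BuLi would metalate a benzylic CH2 (Wittig rearrangement) and an alkoxy group would steer lithiation next to oxygen. The first ketone stays masked as its tetrahedral adduct, because a free methyl ketone would be enolised in the second metalation.
Remark 3: ring E and O4 of ring A travel as methyl and benzyl ethers through chain assembly and are exchanged for acetates before the oxidation. C2 and C6 of a 3,4,5-trialkoxyphenyl ether are each ortho to two oxygens and para to a third, and would be hydroxylated by CF3CO3H.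

Step 1
Reactants: 1 4-fluorophenol
Product: 2 (4-fluorophenoxy)tri(propan-2-yl)silane
Conditions: TIPSCl, imidazole, DMF, rt
Reagents that add atoms: chlorotri(propan-2-yl)silane (TIPSCl), CC(C)[Si](Cl)(C(C)C)C(C)C
Why: O-silylation of a phenol; the bulky TIPS ether neither coordinates alkyllithiums nor leaves its ortho hydrogens accessible, so the later metalation should go beside fluorine, and it has no acidic benzylic CH2.

Step 2
Reactants: 2 (4-fluorophenoxy)tri(propan-2-yl)silane; 3 N-methoxy-N-methylacetamide (two portions)
Product: 8 1,1'-[2-fluoro-5-(triisopropylsilyloxy)-1,3-phenylene]di(ethan-1-one), via aryllithium 4 (not isolated), via mono-adduct lithium alkoxide 5 (not isolated), via lithiated mono-adduct 6 (not isolated), via bis-adduct dilithium dialkoxide 7 (not isolated)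
Conditions: s-BuLi (1.1 equiv), TMEDA, THF, −78 °C; 3 (1.05 equiv), −78 °C; s-BuLi (1.3 equiv), −78 °C; 3 (1.5 equiv), −78 to 0 °C; aq. NH4Cl, then dilute HCl
Reagents that add atoms: none
Why: Fluorine-directed ortho-lithiation and Weinreb ketone synthesis run twice in one flask; the chelated tetrahedral adduct 5 should persist at −78 °C and mask the first carbonyl against enolisation while the second fluorine-acidified position is lithiated, and both ketones are released only on acidic work-up.

Step 3
Reactants: 8 1,1'-[2-fluoro-5-(triisopropylsilyloxy)-1,3-phenylene]di(ethan-1-one)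
Product: 10 1,1'-[5-(benzyloxy)-2-fluoro-1,3-phenylene]di(ethan-1-one), via caesium phenolate 9 (not isolated)
Conditions: CsF, BnBr, DMF, rt
Reagents that add atoms: benzyl bromide, BrCc1ccccc1
Why: Fluoride desilylation followed at once by Williamson alkylation; with excess BnBr at rt the phenolate should be benzylated faster than it can displace a ring fluoride, and the benzyl ether, unlike the silyl ether, withstands the fluoride set free in the coupling steps.

Step 4
Reactants: 11 3,4,5-trimethoxyphenol; 10 1,1'-[5-(benzyloxy)-2-fluoro-1,3-phenylene]di(ethan-1-one)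
Product: 12 1,1'-[5-(benzyloxy)-2-(3,4,5-trimethoxyphenoxy)-1,3-phenylene]di(ethan-1-one) (diacetyl dimer benzyl ether, rings E and D)
Conditions: K2CO3, DMF, 80 °C, under argon
Reagents that add atoms: none
Why: Nucleophilic aromatic substitution by addition–elimination; the fluorine-bearing carbon lies between two ortho acetyl groups that stabilise the Meisenheimer intermediate, and K2CO3 deprotonates the phenol but not the methyl ketones to any useful extent.

Step 5
Reactants: 12 diacetyl dimer benzyl ether
Product: 13 1,1'-[5-hydroxy-2-(3,4,5-trimethoxyphenoxy)-1,3-phenylene]di(ethan-1-one) (diacetyl dimer phenol)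
Conditions: H2 (1 atm), Pd/C, EtOAc, rt
Reagents that add atoms: none
Why: Hydrogenolysis of a benzyl aryl ether; over Pd/C at ambient pressure in neutral EtOAc this should be much faster than hydrogenation of the aryl ketones, and the diaryl and methyl ethers are inert.

Step 6
Reactants: 13 diacetyl dimer phenol; 10 1,1'-[5-(benzyloxy)-2-fluoro-1,3-phenylene]di(ethan-1-one)
Product: 14 tetraacetyl trimer benzyl ether (rings E, D, C: 2,6-diacetyl-4-(benzyloxy)phenoxy group on C1 of the 3,5-diacetyl-4-(3,4,5-trimethoxyphenoxy)phenyl ring)
Conditions: K2CO3, DMF, 80–90 °C, under argon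
Reagents that add atoms: none
Why: Nucleophilic aromatic substitution as in step 4; the phenoxide of 13 has its acetyl groups meta and no ortho substituent, so it stays nucleophilic, and fluoride should be displaced far faster than the aryloxide on the already formed, equally activated ether carbon.

Step 7
Reactants: 14 tetraacetyl trimer benzyl ether
Product: 15 tetraacetyl trimer phenol
Conditions: H2 (1 atm), Pd/C, EtOAc, rt
Reagents that add atoms: none
Why: Hydrogenolysis of the benzyl aryl ether as in step 5, stopped at consumption of 14 so that the four ketones are not reduced.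

Step 8
Reactants: 15 tetraacetyl trimer phenol; 10 1,1'-[5-(benzyloxy)-2-fluoro-1,3-phenylene]di(ethan-1-one)
Product: 16 hexaacetyl tetramer benzyl ether (rings E, D, C, B)
Conditions: K2CO3, DMF, 80–90 °C, under argon
Reagents that add atoms: none
Why: Nucleophilic aromatic substitution as in step 6; the nucleophilic end of the chain has the same substitution as 13, so the same reactivity is expected.

Step 9
Reactants: 16 hexaacetyl tetramer benzyl ether
Product: 17 hexaacetyl tetramer phenol
Conditions: H2 (1 atm), Pd/C, EtOAc–THF, rt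
Reagents that add atoms: none
Why: Hydrogenolysis of the benzyl aryl ether as in step 5; THF is added only for solubility.

Step 10
Reactants: 17 hexaacetyl tetramer phenol; 10 1,1'-[5-(benzyloxy)-2-fluoro-1,3-phenylene]di(ethan-1-one)
Product: 18 octaacetyl pentamer with benzyl ether at O4 of ring A and methyl ethers at O3, O4 and O5 of ring E
Conditions: K2CO3, DMF, 90 °C, under argon
Reagents that add atoms: none
Why: Nucleophilic aromatic substitution as in step 6; all rings of the chain are electron-poor and air-stable, so the fourth coupling should differ from the earlier ones only in rate.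

Step 11
Reactants: 18 octaacetyl pentamer benzyl ether trimethyl ether
Product: 19 octaacetyl pentamer tetraphenol (free OH at C4 of ring A and at C3, C4 and C5 of ring E)
Conditions: BBr3 (large excess), CH2Cl2, −78 °C to rt; ice-water
Reagents that add atoms: none
Why: Lewis acid cleavage of alkyl aryl ethers (bromide attack on the boron-complexed ether); BBr3 removes the benzyl and the three methyl groups in one operation, leaves diaryl ethers untouched and only complexes reversibly to aryl ketones.

Step 12
Reactants: 19 octaacetyl pentamer tetraphenol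
Product: 20 octaacetyl pentamer tetraacetate (acetoxy at C4 of ring A and at C3, C4 and C5 of ring E)
Conditions: Ac2O, pyridine, DMAP (cat.), CH2Cl2, 0 °C to rt, under argon
Reagents that add atoms: acetic anhydride, CC(=O)OC(C)=O
Why: O-acetylation of phenols by nucleophilic catalysis; it is run on crude 19 under argon so that the pyrogallol-type ring E is capped before it can autoxidise, and it makes every ring electron-poor for the oxidation.

Step 13
Reactants: 20 octaacetyl pentamer tetraacetate
Product: 21 dodecaacetate of the target (acetoxy at C2, C4, C6 of ring A, at C3 and C5 of rings B, C and D, and at C3, C4, C5 of ring E)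
Conditions: urea·H2O2, (CF3CO)2O, Na2HPO4, CH2Cl2, 0 °C to rt (CF3CO3H formed in the flask, large excess)
Reagents that add atoms: trifluoroperacetic acid, OOC(=O)C(F)(F)F (made in the flask from urea–hydrogen peroxide, NC(N)=O.OO, and trifluoroacetic anhydride, O=C(OC(=O)C(F)(F)F)C(F)(F)F)
Why: Each ketone adds CF3CO3H to give a Criegee adduct, from which the aryl group migrates to oxygen with loss of trifluoroacetate; every migrating carbon (C2 and C6 of ring A, C3 and C5 of rings B, C and D) is ortho to a diaryl ether oxygen that supports the developing positive charge, and methyl is the poorest migrating group, so aryl acetates and not methyl esters should form. The closest known reaction is the Baeyer–Villiger oxidation of ortho-alkoxy and ortho-aryloxy acetophenones to aryl acetates with buffered trifluoroperacetic acid, a reagent that also oxidises electron-poor acetophenones. The step closes no ring and creates no stereocentre. The selectivity needed is aryl over methyl migration at all eight sites without electrophilic hydroxylation of any ring. It is secured because every oxygen substituent in 20 and in each partly oxidised intermediate is an acetate or a diaryl ether flanked by acyl or acyloxy groups, so no ring is activated enough for attack by the peracid, while Na2HPO4 takes up the CF3CO2H that could otherwise cleave the aryl acetates. The strongly electrophilic peracid in excess is chosen because the first migration on each ring occurs while that ring still carries a second acetyl group.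

Step 14
Reactants: 21 dodecaacetate of the target
Product: 22 2-{3,5-dihydroxy-4-[3,5-dihydroxy-4-[3,5-dihydroxy-4-(3,4,5-trihydroxyphenoxy)phenoxy]phenoxy]phenoxy}benzene-1,3,5-triol (target)
Conditions: 2 M HCl, 1,4-dioxane–H2O (degassed), 60 °C, under argon
Reagents that add atoms: none
Why: Acid-catalysed hydrolysis of aryl acetates by acyl–oxygen cleavage; the pyrogallol- and phloroglucinol-type rings are never present as air-sensitive phenolates, water as the only nucleophile cannot alkylate them, and diaryl ethers are inert to dilute acid.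

Compound list
1 | 4-fluorophenol | Oc1ccc(F)cc1 | starting material
2 | (4-fluorophenoxy)tri(propan-2-yl)silane | CC(C)[Si](Oc1ccc(F)cc1)(C(C)C)C(C)C | intermediate
3 | N-methoxy-N-methylacetamide | CON(C)C(C)=O | starting material
4 | [2-fluoro-5-(triisopropylsilyloxy)phenyl]lithium | [Li]c1cc(O[Si](C(C)C)(C(C)C)C(C)C)ccc1F | intermediate
5 | lithium 1-[2-fluoro-5-(triisopropylsilyloxy)phenyl]-1-[methoxy(methyl)amino]ethan-1-olate (racemic) | [Li+].CON(C)C(C)([O-])c1cc(O[Si](C(C)C)(C(C)C)C(C)C)ccc1F | intermediate
6 | lithium 1-[2-fluoro-3-lithio-5-(triisopropylsilyloxy)phenyl]-1-[methoxy(methyl)amino]ethan-1-olate (racemic) | [Li+].[Li]c1cc(O[Si](C(C)C)(C(C)C)C(C)C)cc(C(C)([O-])N(C)OC)c1F | intermediate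
7 | dilithium 1,1'-[2-fluoro-5-(triisopropylsilyloxy)-1,3-phenylene]bis{1-[methoxy(methyl)amino]ethan-1-olate} (mixture of diastereomers) | [Li+].[Li+].CON(C)C(C)([O-])c1cc(O[Si](C(C)C)(C(C)C)C(C)C)cc(C(C)([O-])N(C)OC)c1F | intermediate
8 | 1,1'-[2-fluoro-5-(triisopropylsilyloxy)-1,3-phenylene]di(ethan-1-one) | CC(=O)c1cc(O[Si](C(C)C)(C(C)C)C(C)C)cc(C(C)=O)c1F | intermediate
9 | caesium 3,5-diacetyl-4-fluorophenolate | [Cs+].CC(=O)c1cc([O-])cc(C(C)=O)c1F | intermediate
10 | 1,1'-[5-(benzyloxy)-2-fluoro-1,3-phenylene]di(ethan-1-one) | CC(=O)c1cc(OCc2ccccc2)cc(C(C)=O)c1F | intermediate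
11 | 3,4,5-trimethoxyphenol | COc1cc(O)cc(OC)c1OC | starting material
12 | 1,1'-[5-(benzyloxy)-2-(3,4,5-trimethoxyphenoxy)-1,3-phenylene]di(ethan-1-one) (diacetyl dimer benzyl ether) | CC(=O)c1cc(OCc2ccccc2)cc(C(C)=O)c1Oc3cc(OC)c(OC)c(OC)c3 | intermediate
13 | 1,1'-[5-hydroxy-2-(3,4,5-trimethoxyphenoxy)-1,3-phenylene]di(ethan-1-one) (diacetyl dimer phenol) | CC(=O)c1cc(O)cc(C(C)=O)c1Oc2cc(OC)c(OC)c(OC)c2 | intermediate
14 | tetraacetyl trimer benzyl ether (rings E, D, C) | CC(=O)c1cc(OCc2ccccc2)cc(C(C)=O)c1Oc3cc(C(C)=O)c(Oc4cc(OC)c(OC)c(OC)c4)c(C(C)=O)c3 | intermediate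
15 | tetraacetyl trimer phenol | CC(=O)c1cc(O)cc(C(C)=O)c1Oc2cc(C(C)=O)c(Oc3cc(OC)c(OC)c(OC)c3)c(C(C)=O)c2 | intermediate
16 | hexaacetyl tetramer benzyl ether (rings E, D, C, B) | CC(=O)c1cc(OCc2ccccc2)cc(C(C)=O)c1Oc3cc(C(C)=O)c(Oc4cc(C(C)=O)c(Oc5cc(OC)c(OC)c(OC)c5)c(C(C)=O)c4)c(C(C)=O)c3 | intermediate
17 | hexaacetyl tetramer phenol | CC(=O)c1cc(O)cc(C(C)=O)c1Oc2cc(C(C)=O)c(Oc3cc(C(C)=O)c(Oc4cc(OC)c(OC)c(OC)c4)c(C(C)=O)c3)c(C(C)=O)c2 | intermediate
18 | octaacetyl pentamer, ring A 4-benzyl ether, ring E 3,4,5-trimethyl ether | CC(=O)c1cc(OCc6ccccc6)cc(C(C)=O)c1Oc2cc(C(C)=O)c(Oc3cc(C(C)=O)c(Oc4cc(C(C)=O)c(Oc5cc(OC)c(OC)c(OC)c5)c(C(C)=O)c4)c(C(C)=O)c3)c(C(C)=O)c2 | intermediate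
19 | octaacetyl pentamer tetraphenol | CC(=O)c1cc(O)cc(C(C)=O)c1Oc2cc(C(C)=O)c(Oc3cc(C(C)=O)c(Oc4cc(C(C)=O)c(Oc5cc(O)c(O)c(O)c5)c(C(C)=O)c4)c(C(C)=O)c3)c(C(C)=O)c2 | intermediate
20 | octaacetyl pentamer tetraacetate (key-step precursor) | CC(=O)c1cc(OC(C)=O)cc(C(C)=O)c1Oc2cc(C(C)=O)c(Oc3cc(C(C)=O)c(Oc4cc(C(C)=O)c(Oc5cc(OC(C)=O)c(OC(C)=O)c(OC(C)=O)c5)c(C(C)=O)c4)c(C(C)=O)c3)c(C(C)=O)c2 | intermediate
21 | dodecaacetate of the target (key-step product) | CC(=O)Oc1cc(OC(C)=O)cc(OC(C)=O)c1Oc2cc(OC(C)=O)c(Oc3cc(OC(C)=O)c(Oc4cc(OC(C)=O)c(Oc5cc(OC(C)=O)c(OC(C)=O)c(OC(C)=O)c5)c(OC(C)=O)c4)c(OC(C)=O)c3)c(OC(C)=O)c2 | intermediate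
22 | 2-{3,5-dihydroxy-4-[3,5-dihydroxy-4-[3,5-dihydroxy-4-(3,4,5-trihydroxyphenoxy)phenoxy]phenoxy]phenoxy}benzene-1,3,5-triol | Oc1cc(O)c(Oc2cc(O)c(Oc3cc(O)c(Oc4cc(O)c(Oc5cc(O)c(O)c(O)c5)c(O)c4)c(O)c3)c(O)c2)c(O)c1 | target

Total step count: 14. Longest linear sequence: 14 steps, from 4-fluorophenol 1 through building block 10 (used in steps 4, 6, 8 and 10) to target 22.

Steps most likely to fail

Step 13. The oxidation may stall part-way, because aryl migration is slow at a ketone whose ring still carries a second acetyl group. Acetates may also be exchanged or cleaved by the acid formed, so that unmasked phenols are over-oxidised. The fallback sets out from 18 and comes back at target 22, forming the same eight C–O bonds by a peroxide rearrangement of alcohols instead of ketones. MeMgBr with anhydrous CeCl3 in THF (−78 to 0 °C) should add to all eight ketones without enolisation to give the octakis(2-hydroxypropan-2-yl) pentamer F1, which has no stereocentre. H2O2 with BF3·OEt2 in CH2Cl2 at 0 °C should convert each tertiary benzylic alcohol into its hydroperoxide, which undergoes Hock rearrangement (aryl migration to oxygen, loss of acetone) to give the octaphenol benzyl ether trimethyl ether F2. BBr3 in CH2Cl2 then cleaves the benzyl and methyl ethers of F2 to give 22.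

Step 2. The second metalation may be incomplete if s-BuLi is tied up in aggregates with the lithium hemiaminal alkoxide, or the tetrahedral adduct may collapse early, so that the freed ketone is enolised or attacked. The fallback sets out from 2 and comes back at 8, using an alkoxide instead of a hemiaminal as the carbonyl surrogate. Lithiation of 2 (s-BuLi, TMEDA, THF, −78 °C) and quenching with acetaldehyde should give racemic 1-[2-fluoro-5-(triisopropylsilyloxy)phenyl]ethan-1-ol F3. A second lithiation with 2.3 equiv s-BuLi (the first equivalent forms the base-stable lithium alkoxide) and acetaldehyde should give the diol 1,1'-[2-fluoro-5-(triisopropylsilyloxy)-1,3-phenylene]di(ethan-1-ol) F4 as a mixture of diastereomers. Dess–Martin periodinane (or activated MnO2) oxidises both benzylic alcohols to 8.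

Step 11. The benzyl bromide formed may benzylate ring E at carbon (Friedel–Crafts), and cleavage may be incomplete because the eight ketones bind the Lewis acid. The fallback sets out from 18 and comes back at 19, removing the benzyl group reductively before any Lewis acid is present. Hydrogenolysis (H2, Pd/C, EtOAc–THF, as in steps 5, 7 and 9) should give the octaacetyl pentamer phenol trimethyl ether F5. BBr3 in CH2Cl2 then has only the three methyl ethers of F5 to cleave and gives 19.

Further compounds
F1 | step 13 | octakis(2-hydroxypropan-2-yl) pentamer, ring A 4-benzyl ether, ring E 3,4,5-trimethyl ether | CC(C)(O)c1cc(OCc6ccccc6)cc(C(C)(C)O)c1Oc2cc(C(C)(C)O)c(Oc3cc(C(C)(C)O)c(Oc4cc(C(C)(C)O)c(Oc5cc(OC)c(OC)c(OC)c5)c(C(C)(C)O)c4)c(C(C)(C)O)c3)c(C(C)(C)O)c2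
F2 | step 13 | octaphenol pentamer, ring A 4-benzyl ether, ring E 3,4,5-trimethyl ether | Oc1cc(OCc6ccccc6)cc(O)c1Oc2cc(O)c(Oc3cc(O)c(Oc4cc(O)c(Oc5cc(OC)c(OC)c(OC)c5)c(O)c4)c(O)c3)c(O)c2
F3 | step 2 | 1-[2-fluoro-5-(triisopropylsilyloxy)phenyl]ethan-1-ol (racemic) | CC(O)c1cc(O[Si](C(C)C)(C(C)C)C(C)C)ccc1F
F4 | step 2 | 1,1'-[2-fluoro-5-(triisopropylsilyloxy)-1,3-phenylene]di(ethan-1-ol) (mixture of diastereomers) | CC(O)c1cc(O[Si](C(C)C)(C(C)C)C(C)C)cc(C(C)O)c1F
F5 | step 11 | octaacetyl pentamer phenol (ring A 4-OH), ring E 3,4,5-trimethyl ether | CC(=O)c1cc(O)cc(C(C)=O)c1Oc2cc(C(C)=O)c(Oc3cc(C(C)=O)c(Oc4cc(C(C)=O)c(Oc5cc(OC)c(OC)c(OC)c5)c(C(C)=O)c4)c(C(C)=O)c3)c(C(C)=O)c2
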